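Target cannot outrun the partner: each target takes up one partner, so I kept the partner's books for these flasks.

| flask | starting material | partner | remark | time |
|---|---|---|---|---|
| east | 0.12 M | 0.12 M | run made earlier |  |
| north-west | 0.060 M | 0.12 M | run made earlier |  |
| north-east | 0.090 M | 0.12 M | run made earlier |  |
| south-west | 0.12 M | 0.060 M | run made earlier |  |
| alpha | 0.12 M | 0.120 M | everything together at the start | 10 h |
| eta | 0.12 M | 0.120 M (in portions, 5, over 6.0 h) | first portion at the start, last at 6.0 h | 10 h |
| delta | 0.12 M | 0.120 M (fed, over 6.0 h) | all else is in the flask from the start; the feed brings no volume worth counting | 10 h |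
| beta | 0.12 M (fed, over 6.0 h) | 0.120 M | all else is in the flask from the start; the feed brings no volume worth counting | 10 h |

| run | time / h | target / % |
|---|---|---|
| east | 0.833 | 13.3 |
| east | 2.00 | 21.9 |
| east | 4.00 | 29.0 |
| east | 6.00 | 31.4 |
| north-west | 1.00 | 15.1 |
| north-west | 3.00 | 31.4 |
| north-west | 5.00 | 37.3 |
| north-west | 8.00 | 42.2 |
| north-east | 0.667 | 10.6 |
| north-east | 1.33 | 18.9 |
| north-east | 3.00 | 29.1 |
| north-east | 8.00 | 38.1 |
| south-west | 2.00 | 16.4 |
| south-west | 4.00 | 20.1 |
| south-west | 6.00 | 21.4 |
| south-west | 8.00 | 22.1 |

(readings scatter by 0.5 percentage points)

- in percentages every species weighs as the starting material in it: one self-condensation product counts as two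
- the analysis behind the earlier runs scatters by 0.5 percentage points, standard deviation
- reactions considered so far: 2 starting material -> self-condensation product; starting material + partner -> target; partner -> decomposed reagent

- the flask with the highest amount of target, in percent of the starting material charged ("all alike" if they lie within 1.5 percentage points) (alpha / eta / delta / beta / all alike)
- final target, as a percentage of the starting material charged, in alpha
- final target, as a percentage of the starting material charged, in eta
- final target, as a percentage of the starting material charged, in delta
- final target, as a percentage of the starting material charged, in beta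

I followed one number, the catch: target formed per partner charged, in moles. In the east run at 6.00 h the catch stood at 31.4%. The south-west run, with half the partner, read 42.8% at the same 6.00 h, higher than the east run by 11 percentage points. The north-west run, with half the starting material, read 21.1% even at 8.00 h, lower than the east run.

Alpha has the east charges, so I only needed the east run's tail. Its gains were 7.1 points up to 4.00 h, then 2.4 points up to 6.00 h. Each gain was thus 0.338 of the last, so the shrinking row adds 1.2 points and gives 32.6%. The weak link was that ratio, since 2.4 points is a small gain to read with a scatter of 0.5 points. So I moved that gain by 0.71 points either way, the scatter of a difference of two readings, and summed the row again from the same last reading, which gave 31.9% and 33.8%, and I committed to 32.6% for alpha with that width. A feed thins the partner and meets thinner starting material, so the south-west and north-west catches pulled opposite ways and I set no number on the fed flasks.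

The forecast named alpha, with 33.5% there, 27.5% in eta, 26% in delta and 24% in beta, reasoning that “fed partner finds starting material already dimerising”.

The flasks gave alpha as the best: 33.4%, 27.9%, 26.6% and 22.4% in the order above.

    2 starting material → self-condensation product (k = 4.92 × 10⁻⁴ M⁻¹ s⁻¹)
    starting material + partner → target, rate k2*[starting material]*[partner]^0.5 (k = 1.71 × 10⁻⁴ M⁻⁰·⁵ s⁻¹)
    partner → decomposed reagent (k = 9.29 × 10⁻⁵ s⁻¹)

In alpha the partner's half-life by decomposition, 2.1 h at 1.40 h, was shorter than the run's 10 h. At the end 0.49% of the partner stood, the limiting reagent, with 0.0794 M decomposed reagent against 0.0400 M of target, a catch of 33.4%. Delta fed over 1.80 h gave 30.8%, which stood 2.6 points below alpha, more than the margin. With alpha's partner cut to 0.030 M, half the south-west run's, one more step of 11 points on the catch read at 6.00 h gives 53.8%, so 13.6% target; that flask gave 14.2% at 10.0 h.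

All runs stem from a simulated flask from invented constants; noise was put on by code.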